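**Assumption:** positions are numbered as in a non-5-en-9-olide (C1 lactone carbonyl, C2 acyloxy carbon, C5=C6 alkene, C7/C8 diol, C9 propyl-bearing ring carbinol), which makes the target (2R,5E,7R,8S,9R). Ethynylmagnesium bromide solution and (R)-α-hydroxy-γ-butyrolactone are bought.

## Retrosynthetic overview

1. Target ⇒ (acid: acetonide and tert-butyl ester off) ⇒ C2–O acylation of hydroxy lactone 25 with mono-tert-butyl (E,E)-muconate 20 (fragment 3, from a Heck coupling of tert-butyl (E)-3-iodoacrylate with acrylic acid).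
2. 10-membered lactone ⇒ C4–C5 bond by an intramolecular copper hydride/nickel-catalysed anti-Markovnikov hydroalkylation of the terminal alkyne with the tethered primary iodide of ester 23; this also sets the 5E alkene.
3. 23 ⇒ ester of alkyne alcohol 9 (fragment 1, C5–C12) with (2R)-2-silyloxy-4-chlorobutanoic acid 14 (fragment 2, from (R)-α-hydroxy-γ-butyrolactone), then Cl→I exchange.
4. 9 ⇒ (E)-hex-2-enal + ethynyl Grignard; Sharpless kinetic-resolution epoxidation (C7, C9); urethane-assisted epoxide opening with inversion at C8; acetonide.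
5. Ring order: oxirane → 1,3-dioxolan-2-one → 1,3-dioxolane (acetonide) → 10-membered lactone (last); the acetonide is opened in the final step.

## Route

**Fragment 1 (steps 1–5)**

Step 1
Reactants: 1 (E)-hex-2-enal
Product: 3 (±)-(E)-oct-4-en-1-yn-3-ol, via bromomagnesium alkoxide 2 (not isolated)
Conditions: HC≡CMgBr (1.2 equiv), THF, −20 → 0 °C; then sat. aq. NH4Cl
Reagents that add atoms: ethynylmagnesium bromide, C#C[Mg]Br
Why: Grignard 1,2-addition of the alkynyl nucleophile to the enal carbonyl; the racemate is resolved in step 2.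

Step 2
Reactants: 3 (±)-(E)-oct-4-en-1-yn-3-ol
Product: 4 (1R)-1-[(2R,3R)-3-propyloxiran-2-yl]prop-2-yn-1-ol
Conditions: Ti(OiPr)4 (0.15 equiv), D-(−)-diisopropyl tartrate (0.20 equiv), t-BuOOH (0.45 equiv, decane), 4 Å MS, CH2Cl2, −20 °C
Reagents that add atoms: tert-butyl hydroperoxide, CC(C)(C)OO
Why: Sharpless asymmetric epoxidation run as a kinetic resolution: with the D-(−)-tartrate the (S)-enantiomer of 3 is epoxidised fast, on the alkene face fixed by the ligand, to the erythro epoxy alcohol (this fixes C7 and C9 and the trans-oxirane), while the (R)-enantiomer stays largely unreacted and any epoxide from it is the separable threo diastereomer (maximum yield 50%).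

Step 3
Reactants: 4 (1R)-1-[(2R,3R)-3-propyloxiran-2-yl]prop-2-yn-1-ol
Product: 5 (1R)-1-[(2S,3R)-3-propyloxiran-2-yl]prop-2-yn-1-yl N-phenylcarbamate
Conditions: PhNCO (1.3 equiv), pyridine, CH2Cl2, rt
Reagents that add atoms: phenyl isocyanate, O=C=Nc1ccccc1
Why: Carbamoylation of the secondary alcohol with an isocyanate installs the internal oxygen nucleophile; no stereocentre is touched (the oxirane C2 descriptor changes from R to S only through the priority rules).

Step 4
Reactants: 5 (1R)-1-[(2S,3R)-3-propyloxiran-2-yl]prop-2-yn-1-yl N-phenylcarbamate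
Product: 7 (4R,5R)-4-ethynyl-5-[(1R)-1-hydroxybutyl]-1,3-dioxolan-2-one, via iminocarbonate 6 (not isolated)
Conditions: BF3·OEt2 (1.1 equiv), Et2O, −20 °C; then 1 M aq. H2SO4, rt
Reagents that add atoms: water, O
Why: Lewis acid-promoted neighbouring-group opening of the epoxide by the urethane carbonyl oxygen (5-exo attack at C8 with inversion), then hydrolysis of the iminocarbonate; this sets C8 and gives the 7,8-syn/8,9-anti triol pattern with only the C9 hydroxyl free.

Step 5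
Reactants: 7 (4R,5R)-4-ethynyl-5-[(1R)-1-hydroxybutyl]-1,3-dioxolan-2-one
Product: 9 (1R)-1-[(4R,5R)-5-ethynyl-2,2-dimethyl-1,3-dioxolan-4-yl]butan-1-ol, via triol 8 (not isolated)
Conditions: K2CO3 (0.2 equiv), MeOH, rt; evaporate; Me2C(OMe)2 (5 equiv), CSA (0.5 equiv), acetone, rt, 16 h
Reagents that add atoms: 2,2-dimethoxypropane, COC(C)(C)OC
Why: Base-catalysed methanolysis of the cyclic carbonate, then acetonide formation under thermodynamic control: the threo 7,8-diol gives the less strained trans-dioxolane in preference to the cis-dioxolane of the erythro 8,9-diol, so the C9 hydroxyl stays free.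

**Fragment 2 (steps 6–8)**

Step 6
Reactants: 10 (3R)-3-hydroxyoxolan-2-one ((R)-α-hydroxy-γ-butyrolactone)
Product: 11 methyl (2R)-4-chloro-2-hydroxybutanoate
Conditions: HCl (g, sat.), MeOH, ZnCl2 (5 mol%), 45 °C, sealed, 24 h
Reagents that add atoms: hydrogen chloride, Cl; methanol, CO
Why: Acid-mediated lactone opening: chloride attacks C4 of the protonated lactone (SN2, alkyl–oxygen cleavage) and the acid is esterified in situ (Fischer esterification); the C2 stereocentre is not involved.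

Step 7
Reactants: 11 methyl (2R)-4-chloro-2-hydroxybutanoate
Product: 12 methyl (2R)-2-[(tert-butyldimethylsilyl)oxy]-4-chlorobutanoate
Conditions: TBSCl (1.3 equiv), imidazole (2.5 equiv), DMF, rt
Reagents that add atoms: tert-butyldimethylsilyl chloride, CC(C)(C)[Si](C)(C)Cl
Why: Standard silyl ether protection of the α-hydroxyl; a silyl ether has no weak C–H bond near C4 that could interfere with the later radical step.

Step 8
Reactants: 12 methyl (2R)-2-[(tert-butyldimethylsilyl)oxy]-4-chlorobutanoate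
Product: 14 (2R)-2-[(tert-butyldimethylsilyl)oxy]-4-chlorobutanoic acid, via lithium carboxylate 13 (not isolated)
Conditions: LiOH·H2O (1.2 equiv), THF/H2O 3:1, 0 °C, 1 h; then 1 M HCl to pH 3, 0 °C
Reagents that add atoms: lithium hydroxide, [Li+].[OH-]
Why: Ester saponification; at 0 °C the γ-chloro carboxylate closes back to the lactone too slowly to compete (chloride was chosen over bromide or iodide for this reason).

**Fragment 3 (steps 9–11)**

Step 9
Reactants: 15 prop-2-ynoic acid (propiolic acid)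
Product: 16 (E)-3-iodoprop-2-enoic acid
Conditions: 57% aq. HI (1.5 equiv), 90 °C, 24 h
Reagents that add atoms: hydrogen iodide, I
Why: Hydroiodination of the alkynoic acid (conjugate addition of iodide); heating equilibrates the first-formed Z adduct to the thermodynamic E isomer.

Step 10
Reactants: 16 (E)-3-iodoprop-2-enoic acid
Product: 17 tert-butyl (E)-3-iodoprop-2-enoate
Conditions: t-BuOC(=NH)CCl3 (2 equiv), CH2Cl2/cyclohexane, rt, 16 h
Reagents that add atoms: tert-butyl 2,2,2-trichloroacetimidate, CC(C)(C)OC(=N)C(Cl)(Cl)Cl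
Why: Acid-promoted O-alkylation of the carboxylic acid by the imidate (tert-butyl ester formation) under conditions that do not isomerise the iodoalkene.

Step 11
Reactants: 17 tert-butyl (E)-3-iodoprop-2-enoate; 18 prop-2-enoic acid (acrylic acid)
Product: 20 (2E,4E)-6-tert-butoxy-6-oxohexa-2,4-dienoic acid, via potassium carboxylate 19 (not isolated)
Conditions: Pd(OAc)2 (5 mol%), K2CO3 (2.5 equiv), n-Bu4NCl (1 equiv), DMF, 40 °C; then 1 M HCl to pH 3
Reagents that add atoms: none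
Why: Mizoroki–Heck coupling under ligand-free phase-transfer conditions: the iodoalkene geometry is retained and syn-insertion/syn-β-hydride elimination gives the new E alkene, so the E,E half ester is obtained directly.

**Assembly (steps 12–17)**

Step 12
Reactants: 14 (2R)-2-[(tert-butyldimethylsilyl)oxy]-4-chlorobutanoic acid; 9 (1R)-1-[(4R,5R)-5-ethynyl-2,2-dimethyl-1,3-dioxolan-4-yl]butan-1-ol
Product: 22 (1R)-1-[(4R,5R)-5-ethynyl-2,2-dimethyl-1,3-dioxolan-4-yl]butyl (2R)-2-[(tert-butyldimethylsilyl)oxy]-4-chlorobutanoate, via mixed anhydride 21 (not isolated)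
Conditions: 14, 2,4,6-Cl3C6H2COCl (1.1 equiv), Et3N (2.5 equiv), THF, rt, 1 h; then 9, DMAP (0.5 equiv), toluene, rt
Reagents that add atoms: none
Why: Yamaguchi esterification: the mixed anhydride is activated by DMAP and acylates the hindered C9 hydroxyl with retention at C9 and C2.

Step 13
Reactants: 22 (1R)-1-[(4R,5R)-5-ethynyl-2,2-dimethyl-1,3-dioxolan-4-yl]butyl (2R)-2-[(tert-butyldimethylsilyl)oxy]-4-chlorobutanoate
Product: 23 (1R)-1-[(4R,5R)-5-ethynyl-2,2-dimethyl-1,3-dioxolan-4-yl]butyl (2R)-2-[(tert-butyldimethylsilyl)oxy]-4-iodobutanoate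
Conditions: NaI (10 equiv), acetone, reflux, 36 h, dark
Reagents that add atoms: sodium iodide, [Na+].[I-]
Why: Finkelstein halide exchange (SN2 at the primary carbon, driven by precipitation of NaCl) gives the iodide needed for radical activation.

Step 14
Reactants: 23 (1R)-1-[(4R,5R)-5-ethynyl-2,2-dimethyl-1,3-dioxolan-4-yl]butyl (2R)-2-[(tert-butyldimethylsilyl)oxy]-4-iodobutanoate
Product: 24 (2R,5E,7R,8R,9R)-2-[(tert-butyldimethylsilyl)oxy]-7,8-(isopropylidenedioxy)-9-propylnon-5-en-9-olide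
Conditions: (IPr)CuCl (15 mol%; IPr = 1,3-bis(2,6-diisopropylphenyl)imidazol-2-ylidene), NiCl2(dme) (10 mol%; dme = 1,2-dimethoxyethane), 4,4′,4″-tri-tert-butyl-2,2′:6′,2″-terpyridine (12 mol%), (EtO)2MeSiH (2.5 equiv), CsF (3 equiv), 1,4-dioxane/DMA 9:1, 40 °C, 23 added by syringe pump over 12 h (final 2 mM)
Reagents that add atoms: none
Why: Proposed new method: an intramolecular, ring-closing version of alkyne hydroalkylation. The carbene–copper hydride (from Cu–F and the silane) adds syn and anti-Markovnikov to the terminal alkyne to give the (E)-alkenylcopper at C5, the alkenyl group passes to nickel, the monovalent alkenylnickel abstracts iodine from the tethered C4–I, the C4 radical recombines at the same metal, and reductive elimination from trivalent nickel forms C4–C5 and closes the 10-membered lactone with the 5E geometry fixed by the syn-hydrocupration. Because both reacting ends sit on one catalyst-bound molecule, radical generation and capture are intramolecular, which should favour cyclisation over oligomerisation at high dilution. The closest known reaction type is the intermolecular copper hydride/nickel-catalysed anti-Markovnikov hydroalkylation of terminal alkynes with primary alkyl iodides (and its copper-only variant with alkyl triflates), which has not been used to close a ring.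

Step 15
Reactants: 24 (2R,5E,7R,8R,9R)-2-[(tert-butyldimethylsilyl)oxy]-7,8-(isopropylidenedioxy)-9-propylnon-5-en-9-olide
Product: 25 (2R,5E,7R,8R,9R)-2-hydroxy-7,8-(isopropylidenedioxy)-9-propylnon-5-en-9-olide
Conditions: HF·pyridine, pyridine/THF, 0 °C → rt
Reagents that add atoms: none
Why: Fluoride-mediated cleavage of the silyl ether; acetonide, lactone and alkene are stable to buffered HF.

Step 16
Reactants: 25 (2R,5E,7R,8R,9R)-2-hydroxy-7,8-(isopropylidenedioxy)-9-propylnon-5-en-9-olide; 20 (2E,4E)-6-tert-butoxy-6-oxohexa-2,4-dienoic acid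
Product: 26 (2R,5E,7R,8R,9R)-2-{[(2E,4E)-6-tert-butoxy-6-oxohexa-2,4-dienoyl]oxy}-7,8-(isopropylidenedioxy)-9-propylnon-5-en-9-olide
Conditions: 20 (1.5 equiv), i-PrN=C=N-i-Pr (1.6 equiv), DMAP (0.2 equiv), CH2Cl2, 0 °C → rt
Reagents that add atoms: none
Why: Steglich-type carbodiimide esterification of the only free hydroxyl (C2) with the free acid end of the half ester; mild, so C2 is not epimerised.

Step 17
Reactants: 26 (2R,5E,7R,8R,9R)-2-{[(2E,4E)-6-tert-butoxy-6-oxohexa-2,4-dienoyl]oxy}-7,8-(isopropylidenedioxy)-9-propylnon-5-en-9-olide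
Product: 27 (2R,5E,7R,8S,9R)-2-{[(2E,4E)-5-carboxypenta-2,4-dienoyl]oxy}-7,8-dihydroxy-9-propylnon-5-en-9-olide (target)
Conditions: TFA/CH2Cl2/H2O 10:10:1, 0 °C → rt
Reagents that add atoms: none
Why: Acidolysis: the tert-butyl ester loses isobutene and the acetonide is hydrolysed in the same operation, while the lactone, the dienoate ester and both alkene geometries are stable to aqueous TFA (the C8 descriptor becomes S only through the priority rules).

## Compound list

1 | (E)-hex-2-enal | CCC/C=C/C=O | starting material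
2 | bromomagnesium (E)-oct-4-en-1-yn-3-olate (racemic) | CCC/C=C/C(O[Mg]Br)C#C | intermediate (not isolated)
3 | (±)-(E)-oct-4-en-1-yn-3-ol | CCC/C=C/C(O)C#C | intermediate
4 | (1R)-1-[(2R,3R)-3-propyloxiran-2-yl]prop-2-yn-1-ol | C#C[C@@H](O)[C@H]1O[C@@H]1CCC | intermediate
5 | (1R)-1-[(2S,3R)-3-propyloxiran-2-yl]prop-2-yn-1-yl N-phenylcarbamate | C#C[C@@H](OC(=O)Nc1ccccc1)[C@H]2O[C@@H]2CCC | intermediate
6 | (4R,5R)-4-ethynyl-5-[(1R)-1-hydroxybutyl]-N-phenyl-1,3-dioxolan-2-imine | C#C[C@H]1OC(=Nc2ccccc2)O[C@@H]1[C@H](O)CCC | intermediate (not isolated)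
7 | (4R,5R)-4-ethynyl-5-[(1R)-1-hydroxybutyl]-1,3-dioxolan-2-one | C#C[C@H]1OC(=O)O[C@@H]1[C@H](O)CCC | intermediate
8 | (3R,4R,5R)-oct-1-yne-3,4,5-triol | C#C[C@@H](O)[C@H](O)[C@H](O)CCC | intermediate (not isolated)
9 | (1R)-1-[(4R,5R)-5-ethynyl-2,2-dimethyl-1,3-dioxolan-4-yl]butan-1-ol | C#C[C@H]1OC(C)(C)O[C@@H]1[C@H](O)CCC | intermediate
10 | (3R)-3-hydroxyoxolan-2-one | O[C@@H]1CCOC1=O | starting material
11 | methyl (2R)-4-chloro-2-hydroxybutanoate | COC(=O)[C@H](O)CCCl | intermediate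
12 | methyl (2R)-2-[(tert-butyldimethylsilyl)oxy]-4-chlorobutanoate | COC(=O)[C@H](O[Si](C)(C)C(C)(C)C)CCCl | intermediate
13 | lithium (2R)-2-[(tert-butyldimethylsilyl)oxy]-4-chlorobutanoate | [Li+].[O-]C(=O)[C@H](O[Si](C)(C)C(C)(C)C)CCCl | intermediate (not isolated)
14 | (2R)-2-[(tert-butyldimethylsilyl)oxy]-4-chlorobutanoic acid | OC(=O)[C@H](O[Si](C)(C)C(C)(C)C)CCCl | intermediate
15 | prop-2-ynoic acid | OC(=O)C#C | starting material
16 | (E)-3-iodoprop-2-enoic acid | OC(=O)/C=C/I | intermediate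
17 | tert-butyl (E)-3-iodoprop-2-enoate | CC(C)(C)OC(=O)/C=C/I | intermediate
18 | prop-2-enoic acid | OC(=O)C=C | starting material
19 | potassium (2E,4E)-6-tert-butoxy-6-oxohexa-2,4-dienoate | [K+].[O-]C(=O)/C=C/C=C/C(=O)OC(C)(C)C | intermediate (not isolated)
20 | (2E,4E)-6-tert-butoxy-6-oxohexa-2,4-dienoic acid | OC(=O)/C=C/C=C/C(=O)OC(C)(C)C | intermediate
21 | (2R)-2-[(tert-butyldimethylsilyl)oxy]-4-chlorobutanoic 2,4,6-trichlorobenzoic anhydride | O=C(OC(=O)c1c(Cl)cc(Cl)cc1Cl)[C@H](O[Si](C)(C)C(C)(C)C)CCCl | intermediate (not isolated)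
22 | (1R)-1-[(4R,5R)-5-ethynyl-2,2-dimethyl-1,3-dioxolan-4-yl]butyl (2R)-2-[(tert-butyldimethylsilyl)oxy]-4-chlorobutanoate | C#C[C@H]1OC(C)(C)O[C@@H]1[C@H](OC(=O)[C@H](O[Si](C)(C)C(C)(C)C)CCCl)CCC | intermediate
23 | (1R)-1-[(4R,5R)-5-ethynyl-2,2-dimethyl-1,3-dioxolan-4-yl]butyl (2R)-2-[(tert-butyldimethylsilyl)oxy]-4-iodobutanoate | C#C[C@H]1OC(C)(C)O[C@@H]1[C@H](OC(=O)[C@H](O[Si](C)(C)C(C)(C)C)CCI)CCC | intermediate
24 | (2R,5E,7R,8R,9R)-2-[(tert-butyldimethylsilyl)oxy]-7,8-(isopropylidenedioxy)-9-propylnon-5-en-9-olide | CCC[C@H]1OC(=O)[C@H](O[Si](C)(C)C(C)(C)C)CC/C=C/[C@H]2OC(C)(C)O[C@H]12 | intermediate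
25 | (2R,5E,7R,8R,9R)-2-hydroxy-7,8-(isopropylidenedioxy)-9-propylnon-5-en-9-olide | CCC[C@H]1OC(=O)[C@H](O)CC/C=C/[C@H]2OC(C)(C)O[C@H]12 | intermediate
26 | (2R,5E,7R,8R,9R)-2-{[(2E,4E)-6-tert-butoxy-6-oxohexa-2,4-dienoyl]oxy}-7,8-(isopropylidenedioxy)-9-propylnon-5-en-9-olide | CCC[C@H]1OC(=O)[C@H](OC(=O)/C=C/C=C/C(=O)OC(C)(C)C)CC/C=C/[C@H]2OC(C)(C)O[C@H]12 | intermediate
27 | (2R,5E,7R,8S,9R)-2-{[(2E,4E)-5-carboxypenta-2,4-dienoyl]oxy}-7,8-dihydroxy-9-propylnon-5-en-9-olide | CCC[C@H]1OC(=O)[C@H](OC(=O)/C=C/C=C/C(=O)O)CC/C=C/[C@@H](O)[C@@H]1O | target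

## Step count and risks

Total: 17 steps. Longest linear sequence: 11 steps (steps 1–5, then 12–17).

**Step 14 (proposed new ring closure).** The likely failure modes are intermolecular oligomerisation, simple reduction of the C–I bond, and protodemetalation of the alkenylcopper to the terminal alkene. The fallback closes the ring by C–O bond formation with known chemistry; it sets out from 12 and 9 and comes back at 24. Finkelstein exchange on 12 (NaI, acetone) gives methyl (2R)-2-[(tert-butyldimethylsilyl)oxy]-4-iodobutanoate F1. Palladium-catalysed hydrostannation of 9 (Bu3SnH, PdCl2(PPh3)2, THF) gives (1R)-1-[(4R,5R)-2,2-dimethyl-5-[(E)-2-(tributylstannyl)ethenyl]-1,3-dioxolan-4-yl]butan-1-ol F2, and iododestannylation (I2, CH2Cl2, 0 °C) gives (1R)-1-[(4R,5R)-5-[(E)-2-iodoethenyl]-2,2-dimethyl-1,3-dioxolan-4-yl]butan-1-ol F3. Zinc insertion into F1 (Zn dust, LiCl, THF) gives [(3R)-3-[(tert-butyldimethylsilyl)oxy]-4-methoxy-4-oxobutyl](iodo)zinc F4, used in excess in a Negishi coupling with F3 (Pd(OAc)2, SPhos, THF) to give methyl (2R,5E)-2-[(tert-butyldimethylsilyl)oxy]-6-[(4R,5R)-5-[(1R)-1-hydroxybutyl]-2,2-dimethyl-1,3-dioxolan-4-yl]hex-5-enoate F5. Saponification (LiOH, THF/H2O) gives (2R,5E)-2-[(tert-butyldimethylsilyl)oxy]-6-[(4R,5R)-5-[(1R)-1-hydroxybutyl]-2,2-dimethyl-1,3-dioxolan-4-yl]hex-5-enoic acid F6, and Yamaguchi macrolactonisation at high dilution (2,4,6-trichlorobenzoyl chloride, Et3N, then DMAP, toluene, 80 °C) closes the ring to 24.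

**Step 5 (placement of the acetonide on the triol).** The 8,9-acetonide may form in a significant amount. The fallback makes the placement unambiguous by blocking the C9 hydroxyl first; it sets out from 7 and comes back at 9. Etherification of 7 (4-methoxybenzyl trichloroacetimidate, cat. CSA) gives (4R,5R)-4-ethynyl-5-[(1R)-1-[(4-methoxybenzyl)oxy]butyl]-1,3-dioxolan-2-one F7. Carbonate methanolysis (K2CO3, MeOH) gives (3R,4S,5R)-5-[(4-methoxybenzyl)oxy]oct-1-yne-3,4-diol F8, and acetonide formation (2,2-dimethoxypropane, CSA) gives (4R,5R)-4-ethynyl-5-[(1R)-1-[(4-methoxybenzyl)oxy]butyl]-2,2-dimethyl-1,3-dioxolane F9. Oxidative removal of the benzyl ether (DDQ, CH2Cl2/buffer) gives 9.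

**Step 6 (lactone opening with HCl/MeOH).** The risks are incomplete conversion and reversion to the lactone. The fallback installs the halide only after the ester bond is made; it sets out from 10 (and uses 9) and comes back at 23. Silylation of 10 (TBSCl, imidazole) gives (3R)-3-[(tert-butyldimethylsilyl)oxy]oxolan-2-one F10, and NaOH (1 equiv, MeOH/H2O, then drying) gives sodium (2R)-2-[(tert-butyldimethylsilyl)oxy]-4-hydroxybutanoate F11. Silylation (TBSCl, imidazole, DMF) gives tert-butyldimethylsilyl (2R)-2,4-bis[(tert-butyldimethylsilyl)oxy]butanoate F12, whose silyl ester is cleaved (K2CO3, MeOH/THF/H2O) to (2R)-2,4-bis[(tert-butyldimethylsilyl)oxy]butanoic acid F13. Yamaguchi esterification with 9 gives (1R)-1-[(4R,5R)-5-ethynyl-2,2-dimethyl-1,3-dioxolan-4-yl]butyl (2R)-2,4-bis[(tert-butyldimethylsilyl)oxy]butanoate F14. Buffered HF·pyridine at 0 °C removes only the primary silyl ether to give (1R)-1-[(4R,5R)-5-ethynyl-2,2-dimethyl-1,3-dioxolan-4-yl]butyl (2R)-2-[(tert-butyldimethylsilyl)oxy]-4-hydroxybutanoate F15, which is converted at once (I2, PPh3, imidazole, CH2Cl2, 0 °C) into 23.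

## Further compounds

F1 | step 14 | methyl (2R)-2-[(tert-butyldimethylsilyl)oxy]-4-iodobutanoate | COC(=O)[C@H](O[Si](C)(C)C(C)(C)C)CCI
F2 | step 14 | (1R)-1-[(4R,5R)-2,2-dimethyl-5-[(E)-2-(tributylstannyl)ethenyl]-1,3-dioxolan-4-yl]butan-1-ol | CCCC[Sn](CCCC)(CCCC)/C=C/[C@H]1OC(C)(C)O[C@@H]1[C@H](O)CCC
F3 | step 14 | (1R)-1-[(4R,5R)-5-[(E)-2-iodoethenyl]-2,2-dimethyl-1,3-dioxolan-4-yl]butan-1-ol | I/C=C/[C@H]1OC(C)(C)O[C@@H]1[C@H](O)CCC
F4 | step 14 | [(3R)-3-[(tert-butyldimethylsilyl)oxy]-4-methoxy-4-oxobutyl](iodo)zinc | COC(=O)[C@H](O[Si](C)(C)C(C)(C)C)CC[Zn]I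
F5 | step 14 | methyl (2R,5E)-2-[(tert-butyldimethylsilyl)oxy]-6-[(4R,5R)-5-[(1R)-1-hydroxybutyl]-2,2-dimethyl-1,3-dioxolan-4-yl]hex-5-enoate | COC(=O)[C@H](O[Si](C)(C)C(C)(C)C)CC/C=C/[C@H]1OC(C)(C)O[C@@H]1[C@H](O)CCC
F6 | step 14 | (2R,5E)-2-[(tert-butyldimethylsilyl)oxy]-6-[(4R,5R)-5-[(1R)-1-hydroxybutyl]-2,2-dimethyl-1,3-dioxolan-4-yl]hex-5-enoic acid | OC(=O)[C@H](O[Si](C)(C)C(C)(C)C)CC/C=C/[C@H]1OC(C)(C)O[C@@H]1[C@H](O)CCC
F7 | step 5 | (4R,5R)-4-ethynyl-5-[(1R)-1-[(4-methoxybenzyl)oxy]butyl]-1,3-dioxolan-2-one | C#C[C@H]1OC(=O)O[C@@H]1[C@H](OCc2ccc(OC)cc2)CCC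
F8 | step 5 | (3R,4S,5R)-5-[(4-methoxybenzyl)oxy]oct-1-yne-3,4-diol | C#C[C@@H](O)[C@H](O)[C@H](OCc1ccc(OC)cc1)CCC
F9 | step 5 | (4R,5R)-4-ethynyl-5-[(1R)-1-[(4-methoxybenzyl)oxy]butyl]-2,2-dimethyl-1,3-dioxolane | C#C[C@H]1OC(C)(C)O[C@@H]1[C@H](OCc2ccc(OC)cc2)CCC
F10 | step 6 | (3R)-3-[(tert-butyldimethylsilyl)oxy]oxolan-2-one | CC(C)(C)[Si](C)(C)O[C@@H]1CCOC1=O
F11 | step 6 | sodium (2R)-2-[(tert-butyldimethylsilyl)oxy]-4-hydroxybutanoate | [Na+].[O-]C(=O)[C@H](O[Si](C)(C)C(C)(C)C)CCO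
F12 | step 6 | tert-butyldimethylsilyl (2R)-2,4-bis[(tert-butyldimethylsilyl)oxy]butanoate | CC(C)(C)[Si](C)(C)OC(=O)[C@H](O[Si](C)(C)C(C)(C)C)CCO[Si](C)(C)C(C)(C)C
F13 | step 6 | (2R)-2,4-bis[(tert-butyldimethylsilyl)oxy]butanoic acid | OC(=O)[C@H](O[Si](C)(C)C(C)(C)C)CCO[Si](C)(C)C(C)(C)C
F14 | step 6 | (1R)-1-[(4R,5R)-5-ethynyl-2,2-dimethyl-1,3-dioxolan-4-yl]butyl (2R)-2,4-bis[(tert-butyldimethylsilyl)oxy]butanoate | C#C[C@H]1OC(C)(C)O[C@@H]1[C@H](OC(=O)[C@H](O[Si](C)(C)C(C)(C)C)CCO[Si](C)(C)C(C)(C)C)CCC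
F15 | step 6 | (1R)-1-[(4R,5R)-5-ethynyl-2,2-dimethyl-1,3-dioxolan-4-yl]butyl (2R)-2-[(tert-butyldimethylsilyl)oxy]-4-hydroxybutanoate | C#C[C@H]1OC(C)(C)O[C@@H]1[C@H](OC(=O)[C@H](O[Si](C)(C)C(C)(C)C)CCO)CCC
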